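I decided to rank the four flasks by how long each one's solid substrate lasts, not by a percentage. The bench habit treats a flask as first-order, so that the percent left at a given time is the same for any charge; I took that as the zero of my scale. The earlier runs break it: at 6.00 h winter held 2% of its solid substrate, dusk far more, 81%.

| flask | solid substrate | remark | time |
|---|---|---|---|
| winter | 0.010 M | run made earlier |  |
| dusk | 0.061 M | run made earlier |  |
| north-east | 0.050 M |  | 15 h |
| south-west | 0.025 M |  | 15 h |
| west | 0.012 M |  | 15 h |
| east | 0.080 M |  | 15 h |

| run | time / h | intermediate / % | product / % | solid substrate / % |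
|---|---|---|---|---|
| winter | 1.33 | 11 | 0 | 71 |
| winter | 2.00 | 24 | 3 | 61 |
| winter | 3.00 | 41 | 2 | 40 |
| winter | 4.00 | 56 | 9 | 21 |
| winter | 6.00 | 75 | 19 | 2 |
| winter | 10.0 | 61 | 40 | 1 |
| winter | 15.0 | 39 | 61 | 0 |
| dusk | 0.833 | 1 | 1 | 95 |
| dusk | 2.50 | 7 | 0 | 90 |
| dusk | 4.00 | 7 | 1 | 88 |
| dusk | 6.00 | 13 | 2 | 81 |
| dusk | 10.0 | 21 | 8 | 69 |
| dusk | 12.0 | 26 | 12 | 60 |
| dusk | 15.0 | 26 | 18 | 51 |

(scatter of a reading: 1.5 percentage points)

- solid, in amounts per volume of the solution: solid substrate
- at the start none of the solid substrate is in solution
- what has only dissolved of solid substrate counts as not reacted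

* the flasks by amount of intermediate, in percent of the solid substrate charged, highest first, at 15 h (north-east / south-west / west / east)
* the amount of intermediate, in percent of the solid substrate charged of the flask you put first, at 15 h
* the amount of intermediate, in percent of the solid substrate charged of the flask you put last, at 15 h

Counted in molarity, the two runs read alike, within their scatter. Dusk lost 0.00199 M h⁻¹ over 15.0 h, and winter 0.00198 M h⁻¹ over 4.00 h. I called this the feed: solid substrate lost per litre and hour while solid lies in the flask, a zero-order rule.

Its border is the ratio of the charge to the feed times 15 h, which stands at one where the solid should just last the asked time: 0.402 for west, 0.836 for south-west, 1.67 for north-east, 2.68 for east. South-west's charge should last 12.5 h, shorter than the asked time, and west's 6.03 h. Above the border I scaled dusk's intermediate reading at 15.0 h by charge, which gave 31.7% for north-east and 19.8% for east. West's charge of 0.012 M lies near winter's 0.010 M, so I took west near winter's reading of 39% at 15.0 h. South-west should fall a little under its scaled 63.4%. That made my order south-west, west, north-east, east.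

The forecast gave the same order, south-west > west > north-east > east, with 58% and 20%, reasoning “While solid remains, intermediate forms at a constant” rate.

The flasks gave south-west > west > north-east > east, with 55.0% in south-west and 21.1% in east.

    starting material → intermediate (k = 0.0187 min⁻¹)
    solid substrate ⇌ starting material, rate k2*(cs2 - [starting material]) while solid is left; crystals form when [starting material] > cs2 (solubility = 38.0 mM, k = 9.19 × 10⁻⁴ min⁻¹)
    intermediate → product (k = 0.00134 min⁻¹)

By the feed, east should have kept 62.6% of its solid substrate, and east held 62.5% at 15.0 h. A further flask, like east but charged with 0.048 M, has a border ratio of 1.61, so by the feed its solid should outlast the asked time, with 37.8% left. It held 37.4% of solid substrate at 15.0 h. Dusk's intermediate scaled to that charge gives 33.0%, and the flask held 35.1%.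

The earlier runs and the new flask come from a simulation with constants of no real substance; noise was put on by code.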